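**Plan**

Locants: ring A = C1–C2–C3–C4=C5–C15–C14, ring B = C5–C6–C7–C8–C13–C14–C15, ring C = C8=C9–C10–C11–C12–C13; C16 = exocyclic CH2 on C1; side chain C1′–C6′ on C12.
Retrosynthesis: C4=C5 is traced to an allylic sulfinic acid (C4–SO2H, C5=C6; retro-ene) and C1=C16 to a ketone. Ring A is then cut at C3–C4 and C1–C2, both made when a C4 allylic sulfonyl carbanion adds to phenyl vinyl sulfone and the new C2 carbanion acylates the C14 ester.
Enabling feature: C2–C3 is an unsubstituted ethano unit between an acyl-level carbon (C1) and a carbon (C4) allylic to C5, and the two anchors C5 and C14 sit 1,3 across C15 on ring B.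
Further cuts: ring B at C5=C6 (ring-closing metathesis); C13–C14 by Ireland–Claisen rearrangement of a tertiary cyclohexenyl ester, which also places C8=C9 and the C9 methyl; ring C from (S)-citronellal and a vinyl ketone.
Forward order: ring C → C13–C14 → ring B → ring A (bicyclo[4.4.1] core) → desulfonylation, methylenation, fluoride-triggered SO2 loss with alkene shift.
Stereochemistry: C1′ from (S)-citronellal; C12 by enamine catalysis; C13 by suprafacial [3,3] transfer from the C9 carbinol; C14 by ketene acetal geometry; 4′E by SeO2; C4=C5 geometry by the ring.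

Key step: step 11

Remark: dienone 3 is not assumed to be commercial and is made in step 1; the sulfonyl-bearing centres C2 and C4 of 23–28 are left uncontrolled because both groups are removed.

**Step 1**
Reactants: 1 pent-4-enoyl chloride; 2 tributyl(ethenyl)stannane
Product: 3 hepta-1,6-dien-3-one
Conditions: Pd(PPh3)4 (2 mol %), THF, 50 °C; distilled and used at once
Reagents that add atoms: none
Why: Stille acylation (zerovalent palladium inserts into the C–Cl bond, vinyl transfer from tin, reductive elimination) should give the vinyl ketone without touching the terminal alkene; no stereocentre is formed.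

**Step 2**
Reactants: 4 (S)-citronellal; 3 hepta-1,6-dien-3-one
Product: 6 (4S)-4-[(2S)-6-methylhept-5-en-2-yl]-2-(prop-2-en-1-yl)cyclohex-2-en-1-one, via keto aldehyde 5 (not isolated)
Conditions: (S)-2-[methoxy(diphenyl)methyl]pyrrolidine (5 mol %), ethyl 3,4-dihydroxybenzoate (20 mol %), neat, 4 °C; then KOH (0.1 M aq), Bu4NOH (cat.), THF–Et2O, reflux
Reagents that add atoms: none
Why: Enamine-catalysed Michael addition to the vinyl ketone should set C12 (S) by attack on the enamine face not shielded by the diarylmethyl group, and the intramolecular aldol condensation (Robinson-type annulation) can only close the six-membered ring through C8, which therefore carries the allyl group.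

**Step 3**
Reactants: 6 enone
Product: 7 (4S)-4-[(2S,5E)-7-hydroxy-6-methylhept-5-en-2-yl]-2-(prop-2-en-1-yl)cyclohex-2-en-1-one
Conditions: SeO2 (0.3 equiv), t-BuOOH (3 equiv), salicylic acid (cat.), CH2Cl2, 23 °C
Reagents that add atoms: tert-butyl hydroperoxide CC(C)(C)OO (terminal oxidant, oxygen delivered through SeO2)
Why: SeO2 allylic oxidation (ene reaction, then [2,3]-sigmatropic shift) should attack the electron-rich trisubstituted alkene at its (E)-methyl group, the enone and the monosubstituted allyl alkene being far less reactive.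

**Step 4**
Reactants: 7 allylic alcohol
Product: 8 (4S)-4-[(2S,5E)-7-{[tert-butyl(diphenyl)silyl]oxy}-6-methylhept-5-en-2-yl]-2-(prop-2-en-1-yl)cyclohex-2-en-1-one
Conditions: t-BuPh2SiCl (1.2 equiv), imidazole (2.5 equiv), DMF, 23 °C
Reagents that add atoms: tert-butyl(chloro)diphenylsilane CC(C)(C)[Si](Cl)(c1ccccc1)c1ccccc1
Why: Silylation of the primary allylic alcohol gives an ether that should survive organolithium, amide base, metathesis and amalgam conditions and fall to fluoride in the last step.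

**Step 5**
Reactants: 8 enone
Product: 10 (1R,4S)-4-[(2S,5E)-7-{[tert-butyl(diphenyl)silyl]oxy}-6-methylhept-5-en-2-yl]-1-methyl-2-(prop-2-en-1-yl)cyclohex-2-en-1-yl acetate, via lithium alkoxide 9 (not isolated)
Conditions: MeLi (1.3 equiv), Et2O, −78 °C; then Ac2O (2 equiv), DMAP (cat.), −78 → 0 °C
Reagents that add atoms: methyllithium [Li]C; acetic anhydride CC(=O)OC(C)=O
Why: 1,2-Addition along the axial trajectory of the half-chair with the C12 side chain pseudo-equatorial should place the new C9–O bond trans to that side chain, and the tertiary lithium alkoxide is acetylated in the same flask.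

**Step 6**
Reactants: 11 3-chloro-2-(chloromethyl)prop-1-ene; 12 2-(trimethylsilyl)ethanethiol
Product: 13 {2-[(2-(chloromethyl)prop-2-en-1-yl)sulfanyl]ethyl}(trimethyl)silane
Conditions: K2CO3, DMF, 0 → 23 °C, 11 in threefold excess
Reagents that add atoms: none
Why: SN2 displacement of one allylic chloride by the thiolate, with excess dichloride to hold back double substitution, installs the latent sulfinate group.

**Step 7**
Reactants: 10 tertiary allylic acetate; 13 allylic chloride
Product: 15 (1R,4S)-4-[(2S,5E)-7-{[tert-butyl(diphenyl)silyl]oxy}-6-methylhept-5-en-2-yl]-1-methyl-2-(prop-2-en-1-yl)cyclohex-2-en-1-yl 4-({[2-(trimethylsilyl)ethyl]sulfanyl}methyl)pent-4-enoate, via lithium enolate 14 (not isolated)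
Conditions: LDA (1.1 equiv), THF, −78 °C; then 13 (1.3 equiv), NaI (cat.), DMPU, −78 → −30 °C
Reagents that add atoms: none
Why: Alkylation of the acetate enolate with the allylic halide should build the C14–C15–C5–C4 chain on the ester, kept cold so that the lithium enolate does not rearrange.

**Step 8**
Reactants: 15 tertiary allylic ester
Product: 19 methyl (2S)-2-{(1R,6S)-6-[(2S,5E)-7-{[tert-butyl(diphenyl)silyl]oxy}-6-methylhept-5-en-2-yl]-3-methyl-2-(prop-2-en-1-yl)cyclohex-2-en-1-yl}-4-({[2-(trimethylsilyl)ethyl]sulfanyl}methyl)pent-4-enoate, via silyl ketene acetal 16 (not isolated), via trimethylsilyl ester 17 (not isolated), via carboxylic acid 18 (not isolated)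
Conditions: LDA (1.2 equiv), THF–DMPU (4:1), −78 °C; Me3SiCl–Et3N, −78 → 50 °C; then MeOH, Me3SiCHN2, toluene, 0 °C
Reagents that add atoms: (trimethylsilyl)diazomethane C[Si](C)(C)C=[N+]=[N-]
Why: In this Ireland–Claisen rearrangement the suprafacial [3,3] shift should deliver C14 to C13 on the face that carried the C9 oxygen (trans to the C12 side chain, 13R) and form the tetrasubstituted C8=C9 alkene regiospecifically, while the (Z)-ketene acetal in a chair-like transition state (the boat is crowded by the C8 allyl group) should give 14S; the acid is then methylated.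

**Step 9**
Reactants: 19 sulfide ester
Product: 20 methyl (2S)-2-{(1R,6S)-6-[(2S,5E)-7-{[tert-butyl(diphenyl)silyl]oxy}-6-methylhept-5-en-2-yl]-3-methyl-2-(prop-2-en-1-yl)cyclohex-2-en-1-yl}-4-({[2-(trimethylsilyl)ethyl]sulfonyl}methyl)pent-4-enoate
Conditions: (NH4)6Mo7O24·4H2O (10 mol %), H2O2 (30% aq, 4 equiv), EtOH, 0 → 23 °C
Reagents that add atoms: hydrogen peroxide OO
Why: Molybdate-catalysed peroxide oxidation should take the sulfide to the sulfone much faster than it epoxidises the alkenes, and the sulfone is the better partner for the ruthenium catalyst in the next step.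

**Step 10**
Reactants: 20 sulfone diene
Product: 21 bicyclic ester (rings B and C closed; C5=C6 and C8=C9 alkenes; CO2Me on C14; CH2SO2CH2CH2SiMe3 on C5; 12S,13R,14S,1′S,4′E)
Conditions: second-generation Grubbs catalyst, (H2IMes)(PCy3)Cl2Ru=CHPh (5 mol %), CH2Cl2 (2 mM), 40 °C
Reagents that add atoms: none
Why: Ring-closing metathesis of the monosubstituted and the 1,1-disubstituted alkene should close the seven-membered ring B with the trisubstituted C5=C6 alkene, the tetrasubstituted and the hindered trisubstituted alkenes being inert.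

**Step 11**
Reactants: 21 bicyclic ester; 22 phenyl vinyl sulfone
Product: 24 tricyclic β-keto bis-sulfone (bicyclo[4.4.1] rings A/B fused to ring C; C1 ketone; PhSO2 on C2; Me3SiCH2CH2SO2 on C4; C5=C6 and C8=C9 alkenes), via lithiated Michael adduct 23 (not isolated)
Conditions: LiHMDS (1.1 equiv), THF, −78 °C; 22 (1.0 equiv), −78 → 23 °C; aq NH4Cl
Reagents that add atoms: none
Why: LiHMDS removes the allylic α-sulfonyl proton at C4 (far more acidic than the C14 ester α-H), the delocalised carbanion adds through its α-carbon to phenyl vinyl sulfone (C4–C3), and the new α-sulfonyl carbanion at C2 acylates the C14 methyl ester (C2–C1), so the vinyl sulfone acts as a CH2–CH2 unit that is electrophilic at one end and nucleophilic at the other. The closest known reaction type is the Michael-initiated ring closure (tandem Michael/Dieckmann annulation) of stabilised carbanions with acceptor alkenes, here run as an anionic [5+2] annulation. Ring A closes in the 7-exo-trig mode at the ester carbonyl, and because the new chain spans C5 and C14 across the C15 bridge this closure completes the bicyclo[4.4.1]undecene core. The new centres C2 and C4 need no control (C2 loses its sulfone in step 12, C4 becomes sp2 in step 14), while C14 keeps the configuration set in step 8 and cannot epimerise once it is a bridgehead. The selectivities needed are α- over γ-attack of the allyl sulfonyl anion (lithium counter-ion in THF without polar cosolvent) and ring closure over a second addition (one equivalent of acceptor, low temperature). The methoxide released deprotonates the β-keto sulfone irreversibly, and an initial five-membered Claisen closure at C4 should be funnelled to the same enolate by Michael addition, aldol closure and retro-aldol ring enlargement.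

**Step 12**
Reactants: 24 β-keto bis-sulfone
Product: 25 tricyclic ketone (C1 ketone; Me3SiCH2CH2SO2 on C4; C5=C6 and C8=C9 alkenes)
Conditions: Al(Hg), THF–H2O (9:1), 0 → 23 °C
Reagents that add atoms: none
Why: Reductive desulfonylation by electron transfer should cleave only the C–S bond α to the ketone (enolate as leaving group) and leave the allylic alkyl sulfone, the silyl ether and the alkenes.

**Step 13**
Reactants: 25 tricyclic ketone
Product: 26 exocyclic methylene sulfone (C1=C16 in place; Me3SiCH2CH2SO2 on C4; C5=C6 alkene)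
Conditions: Cp2TiMe2 (3 equiv), toluene–THF, 70 °C, dark
Reagents that add atoms: dimethyltitanocene [CH3-].[CH3-].[Ti+4].[cH-]1cccc1.[cH-]1cccc1
Why: Petasis methylenation (titanium methylidene, oxatitanacyclobutane, cycloreversion) is non-basic, so it should avoid both enolisation and migration of the C5=C6 alkene into conjugation with the sulfone.

**Step 14**
Reactants: 26 exocyclic methylene sulfone
Product: 29 target, via sulfinate salt 27 (not isolated), via sulfinic acid 28 (not isolated)
Conditions: Bu4NF (6 equiv), THF, 23 → 60 °C; then AcOH, 0 → 23 °C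
Reagents that add atoms: none
Why: Fluoride should cleave the silyl ether and trigger β-elimination of the 2-(trimethylsilyl)ethyl sulfone to the allylic sulfinate; on acidification the allylic sulfinic acid loses SO2 by a retro-ene reaction that delivers hydrogen to C6 and moves the alkene to C4=C5, whose geometry is fixed by the bicyclo[4.4.1] frame.

**Compound list**

1 | pent-4-enoyl chloride | C=CCCC(=O)Cl | starting material
2 | tributyl(ethenyl)stannane | C=C[Sn](CCCC)(CCCC)CCCC | starting material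
3 | hepta-1,6-dien-3-one | C=CCCC(=O)C=C | intermediate
4 | (S)-citronellal, (3S)-3,7-dimethyloct-6-enal | C[C@@H](CCC=C(C)C)CC=O | starting material
5 | (2S)-2-[(2S)-6-methylhept-5-en-2-yl]-5-oxonon-8-enal | C=CCCC(=O)CC[C@@H]([C@@H](C)CCC=C(C)C)C=O | intermediate
6 | (4S)-4-[(2S)-6-methylhept-5-en-2-yl]-2-(prop-2-en-1-yl)cyclohex-2-en-1-one | O=C1CC[C@@H]([C@@H](C)CCC=C(C)C)C=C1CC=C | intermediate
7 | (4S)-4-[(2S,5E)-7-hydroxy-6-methylhept-5-en-2-yl]-2-(prop-2-en-1-yl)cyclohex-2-en-1-one | O=C1CC[C@@H]([C@@H](C)CC/C=C(\C)CO)C=C1CC=C | intermediate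
8 | (4S)-4-[(2S,5E)-7-{[tert-butyl(diphenyl)silyl]oxy}-6-methylhept-5-en-2-yl]-2-(prop-2-en-1-yl)cyclohex-2-en-1-one | O=C1CC[C@@H]([C@@H](C)CC/C=C(\C)CO[Si](c2ccccc2)(c2ccccc2)C(C)(C)C)C=C1CC=C | intermediate
9 | lithium (1R,4S)-4-[(2S,5E)-7-{[tert-butyl(diphenyl)silyl]oxy}-6-methylhept-5-en-2-yl]-1-methyl-2-(prop-2-en-1-yl)cyclohex-2-en-1-olate | [Li+].[O-][C@]1(C)CC[C@@H]([C@@H](C)CC/C=C(\C)CO[Si](c2ccccc2)(c2ccccc2)C(C)(C)C)C=C1CC=C | intermediate
10 | (1R,4S)-4-[(2S,5E)-7-{[tert-butyl(diphenyl)silyl]oxy}-6-methylhept-5-en-2-yl]-1-methyl-2-(prop-2-en-1-yl)cyclohex-2-en-1-yl acetate (acetoxy trans to the side chain) | CC(=O)O[C@]1(C)CC[C@@H]([C@@H](C)CC/C=C(\C)CO[Si](c2ccccc2)(c2ccccc2)C(C)(C)C)C=C1CC=C | intermediate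
11 | 3-chloro-2-(chloromethyl)prop-1-ene | C=C(CCl)CCl | starting material
12 | 2-(trimethylsilyl)ethanethiol | C[Si](C)(C)CCS | starting material
13 | {2-[(2-(chloromethyl)prop-2-en-1-yl)sulfanyl]ethyl}(trimethyl)silane | C=C(CCl)CSCC[Si](C)(C)C | intermediate
14 | lithium enolate of acetate 10 | [Li+].C=C([O-])O[C@]1(C)CC[C@@H]([C@@H](C)CC/C=C(\C)CO[Si](c2ccccc2)(c2ccccc2)C(C)(C)C)C=C1CC=C | intermediate
15 | (1R,4S)-4-[(2S,5E)-7-{[tert-butyl(diphenyl)silyl]oxy}-6-methylhept-5-en-2-yl]-1-methyl-2-(prop-2-en-1-yl)cyclohex-2-en-1-yl 4-({[2-(trimethylsilyl)ethyl]sulfanyl}methyl)pent-4-enoate | C=C(CSCC[Si](C)(C)C)CCC(=O)O[C@]1(C)CC[C@@H]([C@@H](C)CC/C=C(\C)CO[Si](c2ccccc2)(c2ccccc2)C(C)(C)C)C=C1CC=C | intermediate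
16 | (Z)-trimethylsilyl ketene acetal of ester 15 (C15 cis to OSiMe3) | C=C(CSCC[Si](C)(C)C)C/C=C(\O[Si](C)(C)C)O[C@]1(C)CC[C@@H]([C@@H](C)CC/C=C(\C)CO[Si](c2ccccc2)(c2ccccc2)C(C)(C)C)C=C1CC=C | intermediate
17 | trimethylsilyl ester of acid 18 | C=CCC1=C(C)CC[C@@H]([C@@H](C)CC/C=C(\C)CO[Si](c2ccccc2)(c2ccccc2)C(C)(C)C)[C@@H]1[C@@H](C(=O)O[Si](C)(C)C)CC(=C)CSCC[Si](C)(C)C | intermediate
18 | (2S)-2-{(1R,6S)-6-[(2S,5E)-7-{[tert-butyl(diphenyl)silyl]oxy}-6-methylhept-5-en-2-yl]-3-methyl-2-(prop-2-en-1-yl)cyclohex-2-en-1-yl}-4-({[2-(trimethylsilyl)ethyl]sulfanyl}methyl)pent-4-enoic acid | C=CCC1=C(C)CC[C@@H]([C@@H](C)CC/C=C(\C)CO[Si](c2ccccc2)(c2ccccc2)C(C)(C)C)[C@@H]1[C@@H](C(=O)O)CC(=C)CSCC[Si](C)(C)C | intermediate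
19 | methyl ester of acid 18 (sulfide) | C=CCC1=C(C)CC[C@@H]([C@@H](C)CC/C=C(\C)CO[Si](c2ccccc2)(c2ccccc2)C(C)(C)C)[C@@H]1[C@@H](C(=O)OC)CC(=C)CSCC[Si](C)(C)C | intermediate
20 | sulfone of ester 19 | C=CCC1=C(C)CC[C@@H]([C@@H](C)CC/C=C(\C)CO[Si](c2ccccc2)(c2ccccc2)C(C)(C)C)[C@@H]1[C@@H](C(=O)OC)CC(=C)CS(=O)(=O)CC[Si](C)(C)C | intermediate
21 | bicyclic ester: rings B and C; C5=C6 and C8=C9 alkenes; CO2Me on C14; CH2SO2CH2CH2SiMe3 on C5; 12S,13R,14S,1′S,4′E | C1(CS(=O)(=O)CC[Si](C)(C)C)=CCC3=C(C)CC[C@@H]([C@@H](C)CC/C=C(\C)CO[Si](c4ccccc4)(c4ccccc4)C(C)(C)C)[C@@H]3[C@@H](C(=O)OC)C1 | intermediate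
22 | phenyl vinyl sulfone (ethenylsulfonylbenzene) | C=CS(=O)(=O)c1ccccc1 | starting material
23 | lithiated Michael adduct: 21 carrying CH(SO2R)–CH2–CH(Li)SO2Ph at C5 | [Li+].C1(C(C[CH-]S(=O)(=O)c4ccccc4)S(=O)(=O)CC[Si](C)(C)C)=CCC3=C(C)CC[C@@H]([C@@H](C)CC/C=C(\C)CO[Si](c5ccccc5)(c5ccccc5)C(C)(C)C)[C@@H]3[C@@H](C(=O)OC)C1 | intermediate
24 | tricyclic β-keto bis-sulfone: C1 ketone; PhSO2 on C2; Me3SiCH2CH2SO2 on C4; C5=C6 and C8=C9; 12S,13R,14S; epimers at C2 and C4 | O=C1C(S(=O)(=O)c4ccccc4)CC(S(=O)(=O)CC[Si](C)(C)C)C2=CCC3=C(C)CC[C@@H]([C@@H](C)CC/C=C(\C)CO[Si](c5ccccc5)(c5ccccc5)C(C)(C)C)[C@@H]3[C@@H]1C2 | intermediate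
25 | tricyclic ketone: C1 ketone; Me3SiCH2CH2SO2 on C4; C5=C6 and C8=C9 | O=C1CCC(S(=O)(=O)CC[Si](C)(C)C)C2=CCC3=C(C)CC[C@@H]([C@@H](C)CC/C=C(\C)CO[Si](c4ccccc4)(c4ccccc4)C(C)(C)C)[C@@H]3[C@@H]1C2 | intermediate
26 | exocyclic methylene sulfone: C1=C16; Me3SiCH2CH2SO2 on C4; C5=C6 and C8=C9 | C=C1CCC(S(=O)(=O)CC[Si](C)(C)C)C2=CCC3=C(C)CC[C@@H]([C@@H](C)CC/C=C(\C)CO[Si](c4ccccc4)(c4ccccc4)C(C)(C)C)[C@@H]3[C@@H]1C2 | intermediate
27 | tetrabutylammonium C4-sulfinate with free C6′ hydroxyl | C=C1CCC(S(=O)[O-])C2=CCC3=C(C)CC[C@@H]([C@@H](C)CC/C=C(\C)CO)[C@@H]3[C@@H]1C2.CCCC[N+](CCCC)(CCCC)CCCC | intermediate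
28 | allylic C4-sulfinic acid | C=C1CCC(S(=O)O)C2=CCC3=C(C)CC[C@@H]([C@@H](C)CC/C=C(\C)CO)[C@@H]3[C@@H]1C2 | intermediate
29 | CNP0289180.1 (12S,13R,14S,1′S,4′E) | C=C1CCC=C2CCC3=C(C)CC[C@@H]([C@@H](C)CC/C=C(\C)CO)[C@@H]3[C@@H]1C2 | target

**Step count and risks**

Total step count: 14. Longest linear sequence: 13 steps (1, 2, 3, 4, 5, 7, 8, 9, 10, 11, 12, 13, 14); step 6 is a one-step branch.

Step 11. The allyl sulfonyl carbanion may add through its γ-terminus (C6), or the sequence may stop after the conjugate addition because the bridging acylation is slow. The fallback makes the two bonds in separate steps. It sets out from 21: DIBAL-H at −78 °C reduces the ester to the aldehyde F1, vinylmagnesium bromide gives the allylic alcohol F2, and Dess–Martin oxidation gives the vinyl ketone F3, which already holds the C1–C2 bond. Catalytic KOtBu in THF then closes ring A by intramolecular Michael addition of the C4 sulfonyl carbanion to C3 (7-endo-trig). This gives ketone 25 directly, and the route continues with step 13.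

Step 14. The C5=C6 double bond may migrate into conjugation with the sulfone under the basic fluoride before the sulfinate is released, or the C4 epimer present may be unable to align its C–S bond with the alkene for the retro-ene step. The fallback replaces the sulfinic acid route by a hydrazone route and sets out from 26. The C4 carbanion (LDA, −78 °C) is oxidised with MoO5·pyridine·HMPA (oxidative desulfonylation) to the enone F4, which is condensed with tosylhydrazine to the tosylhydrazone F5. Catecholborane and then NaOAc at reflux (reductive 1,3-transposition of an enone hydrazone) should give the silyl ether F6 with the C4=C5 alkene. Bu4NF at 23 °C then gives target 29.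

Step 8. Stereocontrol may be eroded: equatorial attack of MeLi in step 5 would invert C13 after the suprafacial shift, and a boat-like transition state would invert C14. The fallback sets C13 by substrate-controlled conjugate addition and sets out from enone 8. The methyl ester F7 (from the lithium enolate of methyl acetate and 13) is added as its lithium enolate in THF–HMPA to C13 of 8, anti to the C12 side chain. The ring enolate is trapped with N-phenyltriflimide as the enol triflate F8, and iron-catalysed methylation (MeMgBr, Fe(acac)3, THF–NMP, −20 °C) returns to 19 as a C14 epimer mixture. C14 would then be equilibrated with NaOMe in MeOH at the stage of 21, where the ester trans to the C12–C13 bond is expected to be favoured.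

**Further compounds**

F1 | step 11 | aldehyde: 21 with CHO in place of CO2Me on C14 | C1(CS(=O)(=O)CC[Si](C)(C)C)=CCC3=C(C)CC[C@@H]([C@@H](C)CC/C=C(\C)CO[Si](c4ccccc4)(c4ccccc4)C(C)(C)C)[C@@H]3[C@@H](C=O)C1
F2 | step 11 | allylic alcohol: 21 with CH(OH)CH=CH2 on C14 (carbinol epimers) | C1(CS(=O)(=O)CC[Si](C)(C)C)=CCC3=C(C)CC[C@@H]([C@@H](C)CC/C=C(\C)CO[Si](c4ccccc4)(c4ccccc4)C(C)(C)C)[C@@H]3[C@@H](C(O)C=C)C1
F3 | step 11 | vinyl ketone: 21 with C(=O)CH=CH2 on C14 | C1(CS(=O)(=O)CC[Si](C)(C)C)=CCC3=C(C)CC[C@@H]([C@@H](C)CC/C=C(\C)CO[Si](c4ccccc4)(c4ccccc4)C(C)(C)C)[C@@H]3[C@@H](C(=O)C=C)C1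
F4 | step 14 | enone: 26 with C4 ketone conjugated to C5=C6 | C=C1CCC(=O)C2=CCC3=C(C)CC[C@@H]([C@@H](C)CC/C=C(\C)CO[Si](c4ccccc4)(c4ccccc4)C(C)(C)C)[C@@H]3[C@@H]1C2
F5 | step 14 | tosylhydrazone of enone F4 | C=C1CCC(=NNS(=O)(=O)c4ccc(C)cc4)C2=CCC3=C(C)CC[C@@H]([C@@H](C)CC/C=C(\C)CO[Si](c5ccccc5)(c5ccccc5)C(C)(C)C)[C@@H]3[C@@H]1C2
F6 | step 14 | tert-butyldiphenylsilyl ether of the target | C=C1CCC=C2CCC3=C(C)CC[C@@H]([C@@H](C)CC/C=C(\C)CO[Si](c4ccccc4)(c4ccccc4)C(C)(C)C)[C@@H]3[C@@H]1C2
F7 | step 8 | methyl 4-({[2-(trimethylsilyl)ethyl]sulfanyl}methyl)pent-4-enoate | COC(=O)CCC(=C)CSCC[Si](C)(C)C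
F8 | step 8 | enol triflate: C9 triflate of the C8=C9 enol; C13 trans to C12; C14 epimers | C=CCC1=C(OS(=O)(=O)C(F)(F)F)CC[C@@H]([C@@H](C)CC/C=C(\C)CO[Si](c2ccccc2)(c2ccccc2)C(C)(C)C)[C@@H]1C(C(=O)OC)CC(=C)CSCC[Si](C)(C)C
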